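We start from the amounts. Initiator is charged at 10 mol% of the free monomer, so the flask holds 5.00 mM of initiator against 7.4 mM of impurity. Initiator is therefore the reagent charged in the smaller amount, and its balance reads: initiator still unused plus chains begun plus initiator lost otherwise equals the charge.

the same everywhere: initiator 10 mol%; impurity 7.4 mM
- birch: free monomer 0.034 M; run made earlier
- elm: free monomer 0.075 M; run made earlier
- flask: free monomer 0.050 M; time 10 min

| run | time / min | monomer in chains / % | free monomer / % |
|---|---|---|---|
| birch | 1.33 | 13.7 | 84.5 |
| birch | 2.50 | 26.0 | 73.9 |
| birch | 4.00 | 37.8 | 62.3 |
| birch | 5.00 | 44.4 | 55.4 |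
| birch | 6.00 | 50.8 | 48.8 |
| birch | 8.00 | 60.1 | 38.2 |
| elm | 0.500 | 27.7 | 72.3 |
| elm | 1.50 | 60.0 | 38.7 |
| elm | 3.00 | 84.1 | 15.4 |
| elm | 4.00 | 91.7 | 8.4 |
| elm | 6.00 | 96.4 | 2.3 |
| elm | 8.00 | 98.5 | 1.3 |

(readings scatter by 0.5 percentage points)

- whether the average number of monomer units in a chain (chains begun, living or dead) reaches 50 by 10 min (yes / no)
- average number of monomer units in a chain (chains begun, living or dead) at 10 min

- the average divides the monomer in chains by the number of chains begun, living and dead together
- the earlier runs do not show the number of chains; that part of a forecast is a guess

The logarithm of free monomer falls steadily in both runs. The last usable readings give a pseudo-first-order rate constant of 0.120 min⁻¹ for birch and 0.624 min⁻¹ for elm. We carry these to the flask in two ways. A straight line in initiator charged gives 0.317 min⁻¹, and it implies a fixed loss of 2.42 mM of initiator. A power law through the same two runs gives 0.268 min⁻¹. The two part on the rate. We distrust the straight line, since the impurity charged is more than that loss and so gives the figure no ground.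

The parting barely matters for length. The flask's monomer in chains at 10 min, divided by 50, comes to 0.958 mM by the line and 0.932 mM by the power law, because nearly all the free monomer has reacted either way. This is our chain budget: our estimate of the most chains this flask may have begun and still reach the wanted length by the asked time. The balance then says the flask reaches 50 if at least 81.4 % of its initiator begins no chain. The earlier runs do not show the number of chains, so that part stays a guess.

The forecast says no, with a length of 13, holding that “the impurity removes a fixed amount”.

The flask gives yes and 62.3.

    initiator + impurity → spent initiator B (k = 165 M⁻¹ s⁻¹)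
    free monomer + living end → monomer in chains + living end, rate k2*[living end]*[free monomer] (k = 5.88 M⁻¹ s⁻¹)
    free monomer + initiator → spent initiator A (k = 0.831 M⁻¹ s⁻¹)
    free monomer + initiator → living end + monomer in chains (k = 3.11 M⁻¹ s⁻¹)

In the flask at 10 min the living end stands at 0.741 mM, inside the budget. The flask's length passes 50 at 5.17 min with 74.5 % reacted. In the run with half the free monomer and all other amounts as they are, even the whole charge in chains allows a budget of 0.500 mM, and that run ends at a length of 45.4.

Readings and results were generated by integration for an exercise, noise included.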